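The data stem from a simulated flask with constants of no real substance; noise was put on by code.

Every exchange, first or second, spends one incoming ligand and frees one leaving ligand, in each of these closed flasks.

| setting | green | blue | winter | noon | dusk |
|---|---|---|---|---|---|
| starting complex | 0.50 M | 0.50 M | 0.50 M | 0.50 M | 0.50 M |
| incoming ligand | 0.54 equiv | 2.4 equiv | 1.00 equiv | 4.00 equiv | 0.800 equiv |
| remark | run made earlier | run made earlier |  |  |  |
| time |  |  | 50 min | 50 min | 50 min |

- green (time / min: complex with two exchanged / %, starting complex / %): 1.33: 0, 96.8; 4.00: 1.6, 90.2; 8.00: 1.7, 82.0; 10.0: 1.5, 80.2; 15.0: 3.6, 73.2; 20.0: 4.9, 71.6; 25.0: 6.3, 65.0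
- blue (time / min: complex with two exchanged / %, starting complex / %): 2.00: 3.5, 78.3; 3.00: 8.0, 69.6; 5.00: 13.0, 54.2; 8.00: 22.7, 39.3; 10.0: 28.4, 34.9; 15.0: 38.3, 22.7; 25.0: 47.5, 13.3

(readings scatter by 1 percentage point)

* which of these holds the largest part of the starting complex at the end of winter (starting complex / complex with one exchanged / complex with two exchanged)
* which of these holds the largest part of the starting complex at the end of noon (starting complex / complex with one exchanged / complex with two exchanged)
* which of these holds the largest part of the starting complex at the end of dusk (starting complex / complex with one exchanged / complex with two exchanged)
* complex with two exchanged at the end of dusk, in percent of the starting complex charged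

- what is said of complex with two exchanged includes crystals
- crystals is a solid; its amount is given per volume of the solution
- what was read earlier has a scatter of 1 percentage point, one standard deviation
- steps thought possible: starting complex + incoming ligand -> leaving ligand + complex with one exchanged; complex with one exchanged + incoming ligand -> leaving ligand + complex with two exchanged; complex with two exchanged -> over-reaction product; crystals <-> complex with two exchanged

I reckoned in the exposure, the natural logarithm of charged over present [starting complex]. In blue at 10.0 min it read 1.05. I assumed both exchanges equally fast, which puts one-exchanged at the exposure times the starting complex; the readings do not show one-exchanged, so this stayed an assumption. With the mean [incoming ligand] over those minutes, blue gave a reading of 0.112 L mol⁻¹ min⁻¹ for the constant.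

Below an exposure of one, the ligand spent per complex charged about equals the exposure, so exposure climbs towards the equivalents charged, as equivalents times (1 − exp(−constant × [starting complex] charged × time)). With ligand the limiting reagent, that gave 0.752 for dusk and 0.940 for winter, both under one, so starting complex stayed ahead in each. Noon keeps at least 1.00 M of ligand, which gives an exposure of at least 5.62, so two-exchanged led there.

The forecast said starting complex, complex with two exchanged, starting complex and 11%, adding of winter that “this call is uncertain”. The flasks gave starting complex, complex with two exchanged, starting complex and 10.7%.

    starting complex + incoming ligand → leaving ligand + complex with one exchanged (k = 0.00190 L mol⁻¹ s⁻¹)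
    complex with one exchanged + incoming ligand → leaving ligand + complex with two exchanged (k = 0.00230 L mol⁻¹ s⁻¹)
    complex with two exchanged → over-reaction product (k = 3.80 × 10⁻⁴ s⁻¹)
    crystals ⇌ complex with two exchanged, rate k4*(cs4 - [complex with two exchanged]) while solid is left; crystals form when [complex with two exchanged] > cs4 (solubility = 0.220 M, k = 0.0120 s⁻¹)

Dusk ended at an exposure of 0.769 against my 0.752, with one-exchanged at 0.710 of starting complex. The neighbouring flask was dusk with [starting complex] at 0.12 M, the equivalents held. The same reckoning gives an exposure of 0.392, hence 67.5% starting complex. That flask ended with 67.4% starting complex and 25.5% one-exchanged, a ratio of 0.378.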